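**Retrosynthetic overview**

1. Feature: the cyclopentenone ring (C1–C5) is fused at C1/C5 to the seven-membered ring (C1, C5–C10). C7 is the α-carbon between the oxygenated C8 and C11, and C6 is the γ-carbon of the C3 enone, so both ends of the C6–C7 bond are donor carbons and only an oxidative union joins them directly.
2. Torilin ⇒ remove C11 acetate and C8 angelate ⇒ 8,11-diol enone 22 ⇒ (MnO2, MeMgBr, hydride) ⇒ bicyclic enone β-keto ester 19.
3. 19 ⇒ disconnect C6–C7 (opens the seven-membered ring) ⇒ β-keto ester 15, tethered at C1 to a 1-ethoxy-2-methyl-3-methylidenecyclopentene.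
4. 15 ⇒ Peterson methylenation at C5, malonate homologation at C8, copper-catalysed asymmetric methyl addition at C10, aldol condensation at C1 ⇒ ethyl enol ether 2 of dione 1 + aldehyde 3.
5. Ring order: the five-membered ring is present from 1; the seven-membered ring is closed in step 10.

Key step: step 10

Remark: the sense of induction of the copper–ferrocenyl diphosphine catalyst on enone 6 is not asserted, the ligand antipode that gives 10S being the one used; C1 is carried as an epimer mixture from step 4 and is fixed in step 11.

**Route**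

Step 1
Reactants: 1 2-methylcyclopentane-1,3-dione
Product: 2 3-ethoxy-2-methylcyclopent-2-en-1-one
Conditions: EtOH, p-TsOH (cat.), toluene, reflux, Dean–Stark
Reagents that add atoms: ethanol, CCO
Why: Acid-catalysed enol etherification of the symmetric cyclic 1,3-dione with azeotropic removal of water should give the single vinylogous ester.

Step 2
Reactants: 2 3-ethoxy-2-methylcyclopent-2-en-1-one; 3 3-(tert-butyldimethylsilyloxy)propanal
Product: 4 3-ethoxy-5-[1-hydroxy-3-(tert-butyldimethylsilyloxy)propyl]-2-methylcyclopent-2-en-1-one (diastereomer mixture)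
Conditions: LiN(i-Pr)2, THF, −78 °C; then 3, −78 °C; H2O quench
Reagents that add atoms: none
Why: Kinetic deprotonation of the vinylogous ester at its α′ carbon (guaiane C1) followed by aldol addition; the new carbinol centres are removed in the next step.

Step 3
Reactants: 4 aldol adduct
Product: 6 (5E)-3-ethoxy-2-methyl-5-[3-(tert-butyldimethylsilyloxy)propylidene]cyclopent-2-en-1-one, via mesylate 5 (not isolated)
Conditions: MsCl, Et3N, CH2Cl2, 0 °C; then DBU, rt
Reagents that add atoms: none
Why: Mesylation and E1cB elimination complete the aldol condensation and should give the conjugated exocyclic enone as its thermodynamic E isomer.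

Step 4
Reactants: 6 exocyclic enone
Product: 7 3-ethoxy-2-methyl-5-[(2S)-4-(tert-butyldimethylsilyloxy)butan-2-yl]cyclopent-2-en-1-one (C1 epimer mixture, guaiane numbering)
Conditions: MeMgBr, CuBr·SMe2 (5 mol%), 1-[2-(diphenylphosphino)ferrocenyl]ethyldicyclohexylphosphine (Josiphos, 6 mol%, its enantiomer chosen for 10S), t-BuOMe, −75 °C; then MeOH, H2O
Reagents that add atoms: methylmagnesium bromide, C[Mg]Br
Why: Copper-catalysed asymmetric conjugate addition of the Grignard reagent to the s-cis exocyclic enone (the β-ethoxy enone is a far poorer acceptor), in which the chiral diphosphine sets C10 as S; protonation of the magnesium enolate is not expected to be selective, so C1 is left open here.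

Step 5
Reactants: 7 silyl ether ketone
Product: 8 3-ethoxy-5-[(2S)-4-hydroxybutan-2-yl]-2-methylcyclopent-2-en-1-one (C1 epimer mixture)
Conditions: Bu4NF, THF, 0 °C to rt
Reagents that add atoms: none
Why: Fluoride cleavage of the silyl ether, to which the vinylogous ester is inert.

Step 6
Reactants: 8 hydroxy ketone
Product: 9 (3S)-3-(4-ethoxy-3-methyl-2-oxocyclopent-3-en-1-yl)butanoic acid (C1 epimer mixture)
Conditions: TEMPO (20 mol%), PhI(OAc)2, MeCN–pH 7 phosphate buffer, rt
Reagents that add atoms: water, O
Why: Oxoammonium oxidation of the primary alcohol through the aldehyde hydrate to the C8 acid, under buffered conditions that should spare the enol ether.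

Step 7
Reactants: 9 keto acid; 10 potassium methyl malonate
Product: 13 methyl (5S)-5-(4-ethoxy-3-methyl-2-oxocyclopent-3-en-1-yl)-3-oxohexanoate (C1 epimer mixture), via acyl imidazolide 11 (not isolated), via acylmalonic half ester 12 (not isolated)
Conditions: 1,1′-carbonyldiimidazole, THF, rt; then 10, MgCl2, Et3N, MeCN, rt to 40 °C; cold 0.5 M HCl
Reagents that add atoms: none
Why: Masamune–Brooks homologation, in which the acyl imidazolide C-acylates the magnesium enolate of the malonate half ester and the adduct loses CO2; the β-keto ester (C7, C8, ester carbon) is thus completed before the acid-labile diene exists.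

Step 8
Reactants: 13 keto β-keto ester
Product: 14 methyl (5S)-5-{4-ethoxy-2-hydroxy-3-methyl-2-[(trimethylsilyl)methyl]cyclopent-3-en-1-yl}-3-oxohexanoate (diastereomer mixture)
Conditions: NaH (1.05 equiv), THF, 0 °C; then Me3SiCH2Li, CeCl3, THF, −78 °C; aq NaHCO3
Reagents that add atoms: (trimethylsilyl)methyllithium, [Li]C[Si](C)(C)C
Why: Addition stage of the Peterson olefination: with the β-keto ester masked as its sodium enolate, the weakly basic organocerium reagent should add only to the C5 carbonyl of the vinylogous ester.

Step 9
Reactants: 14 β-hydroxysilane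
Product: 15 methyl (5S)-5-(4-ethoxy-3-methyl-2-methylidenecyclopent-3-en-1-yl)-3-oxohexanoate (C1 epimer mixture)
Conditions: KH (2.5 equiv), THF, 0 °C to rt; pH 7 buffer; used at once
Reagents that add atoms: none
Why: Elimination stage of the Peterson olefination: syn-elimination of the potassium β-silyl alkoxide gives the C5=C6 methylidene under basic conditions and keeps the ethyl enol ether, which an acidic elimination would ionise and hydrolyse.

Step 10
Reactants: 15 ethoxydiene β-keto ester
Product: 18 methyl (8S)-3,8-dimethyl-2,6-dioxo-1,2,4,5,6,7,8,8a-octahydroazulene-5-carboxylate (epimers at C1 and C7), via oxocarbenium ion 16 (not isolated), via ethyl hemiketal 17 (not isolated)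
Conditions: (NH4)2Ce(NO3)6 (2.2 equiv), NaHCO3, H2O (5 equiv), MeCN, high dilution, −20 °C to 0 °C
Reagents that add atoms: water, O
Why: Tetravalent cerium oxidises the enol of the β-keto ester to an electrophilic C7 radical, which adds to the terminal methylidene carbon C6; the resulting 1-ethoxyallyl radical is oxidised by the second equivalent to oxocarbenium ion 16, and water gives hemiketal 17, which loses ethanol to release the C3 ketone and the C4=C5 alkene. The closest known reaction type is the cerium- or manganese-mediated oxidative cyclisation of unsaturated β-keto esters onto enol ethers and dienes, applied here to a 1-alkoxydiene. The seven-membered ring closes in the 7-endo-trig mode. Attack at C6 rather than 6-exo attack at C5 is needed, and it is secured because C5 is fully substituted and only the endo mode gives an oxygen-stabilised allylic radical; direct oxidation of the electron-rich diene to its radical cation, followed by attack of the enol at C6, would lead to the same bond. No stereocentre is fixed here: C7 is formed as an enolisable centre and C1 is still a mixture, and both are settled in steps 11 and 12. Bicarbonate buffering, low temperature and a two-electron limit on the oxidant should protect the acid-labile dienol ether and restrain further oxidation of the product.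

Step 11
Reactants: 18 bicyclic enone β-keto ester (C1 mixture)
Product: 19 methyl (8S,8aR)-3,8-dimethyl-2,6-dioxo-1,2,4,5,6,7,8,8a-octahydroazulene-5-carboxylate (C7 labile)
Conditions: DBU, toluene, 50 °C; pH 5 buffer
Reagents that add atoms: none
Why: Thermodynamic epimerisation at C1, the γ-carbon of the cyclopentenone, through the extended dienolate: the C1–C2 bond is held in the enone plane, so the 1R epimer (H1 and H10 trans) keeps the C10 methyl pseudo-equatorial while the other epimer forces it pseudo-axial, and the 1R epimer should therefore prevail.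

Step 12
Reactants: 19 bicyclic enone β-keto ester
Product: 20 methyl (5S,6R,8S,8aR)-2,6-dihydroxy-3,8-dimethyl-1,2,4,5,6,7,8,8a-octahydroazulene-5-carboxylate (C3 carbinol mixture, guaiane numbering)
Conditions: Zn(BH4)2, Et2O–THF, −20 °C to 0 °C
Reagents that add atoms: none
Why: Chelation-controlled hydride reduction: hydride is delivered to the zinc chelate of the β-keto ester from the side of the C7 hydrogen, which makes the C7 ester and the C8 hydroxyl cis, and of the C7 epimers interconverting through the enol the one with the ester pseudo-equatorial on the face of the C10 methyl is expected to react, setting C7 and C8; the enone is reduced 1,2 to a C3 carbinol whose configuration does not matter.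

Step 13
Reactants: 20 diol ester
Product: 21 (5S,6R,8S,8aR)-5-(2-hydroxypropan-2-yl)-3,8-dimethyl-1,2,4,5,6,7,8,8a-octahydroazulene-2,6-diol (C3 carbinol mixture)
Conditions: MeMgBr (excess), THF, 0 °C to rt
Reagents that add atoms: methylmagnesium bromide, C[Mg]Br
Why: Double Grignard addition to the ester after deprotonation of both hydroxyls builds C11 with its two methyls; the enone is masked as the C3 carbinol, so C1 is not acidic and no conjugate addition can occur.

Step 14
Reactants: 21 triol
Product: 22 (5S,6R,8S,8aR)-6-hydroxy-5-(2-hydroxypropan-2-yl)-3,8-dimethyl-4,5,6,7,8,8a-hexahydroazulen-2(1H)-one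
Conditions: MnO2, CH2Cl2, rt
Reagents that add atoms: none
Why: Selective MnO2 oxidation of the allylic C3 alcohol restores the enone and leaves the secondary C8 and tertiary C11 alcohols untouched.

Step 15
Reactants: 22 diol enone; 23 angelic acid
Product: 25 (5S,6R,8S,8aR)-5-(2-hydroxypropan-2-yl)-3,8-dimethyl-2-oxo-1,2,4,5,6,7,8,8a-octahydroazulen-6-yl (2Z)-2-methylbut-2-enoate, via mixed anhydride 24 (not isolated)
Conditions: 23, 2,4,6-trichlorobenzoyl chloride, Et3N, toluene, rt; then 22, 80 °C
Reagents that add atoms: none
Why: Yamaguchi-type esterification through the angelic 2,4,6-trichlorobenzoic mixed anhydride, run without a nucleophilic catalyst so that the Z alkene should not isomerise to the tiglate; only the secondary C8 hydroxyl is acylated.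

Step 16
Reactants: 25 C8 angelate
Product: 26 torilin
Conditions: Ac2O, Sc(OTf)3 (5 mol%), MeCN, −20 °C
Reagents that add atoms: acetic anhydride, CC(=O)OC(C)=O
Why: Lewis acid-catalysed acetylation of the hindered tertiary C11 alcohol at low temperature, under which the angelate geometry and C1 should be unaffected.

**Compound list**

1 | 2-methylcyclopentane-1,3-dione | CC1C(=O)CCC1=O | starting material
2 | 3-ethoxy-2-methylcyclopent-2-en-1-one | CCOC1=C(C)C(=O)CC1 | intermediate
3 | 3-(tert-butyldimethylsilyloxy)propanal | O=CCCO[Si](C)(C)C(C)(C)C | starting material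
4 | 3-ethoxy-5-[1-hydroxy-3-(tert-butyldimethylsilyloxy)propyl]-2-methylcyclopent-2-en-1-one | CCOC1=C(C)C(=O)C(C(O)CCO[Si](C)(C)C(C)(C)C)C1 | intermediate
5 | mesylate of 4 | CCOC1=C(C)C(=O)C(C(CCO[Si](C)(C)C(C)(C)C)OS(C)(=O)=O)C1 | intermediate
6 | (5E)-3-ethoxy-2-methyl-5-[3-(tert-butyldimethylsilyloxy)propylidene]cyclopent-2-en-1-one | CCOC1=C(C)C(=O)/C(=C/CCO[Si](C)(C)C(C)(C)C)C1 | intermediate
7 | 3-ethoxy-2-methyl-5-[(2S)-4-(tert-butyldimethylsilyloxy)butan-2-yl]cyclopent-2-en-1-one, C1 epimers | C[C@@H](CCO[Si](C)(C)C(C)(C)C)C1CC(OCC)=C(C)C1=O | intermediate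
8 | 3-ethoxy-5-[(2S)-4-hydroxybutan-2-yl]-2-methylcyclopent-2-en-1-one, C1 epimers | C[C@@H](CCO)C1CC(OCC)=C(C)C1=O | intermediate
9 | (3S)-3-(4-ethoxy-3-methyl-2-oxocyclopent-3-en-1-yl)butanoic acid, C1 epimers | C[C@@H](CC(=O)O)C1CC(OCC)=C(C)C1=O | intermediate
10 | potassium methyl malonate | COC(=O)CC(=O)[O-].[K+] | starting material
11 | acyl imidazolide of 9 | C[C@@H](CC(=O)n1ccnc1)C1CC(OCC)=C(C)C1=O | intermediate
12 | acylmalonic half ester | COC(=O)C(C(=O)O)C(=O)C[C@H](C)C1CC(OCC)=C(C)C1=O | intermediate
13 | methyl (5S)-5-(4-ethoxy-3-methyl-2-oxocyclopent-3-en-1-yl)-3-oxohexanoate, C1 epimers | COC(=O)CC(=O)C[C@H](C)C1CC(OCC)=C(C)C1=O | intermediate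
14 | methyl (5S)-5-{4-ethoxy-2-hydroxy-3-methyl-2-[(trimethylsilyl)methyl]cyclopent-3-en-1-yl}-3-oxohexanoate | COC(=O)CC(=O)C[C@H](C)C1CC(OCC)=C(C)C1(O)C[Si](C)(C)C | intermediate
15 | methyl (5S)-5-(4-ethoxy-3-methyl-2-methylidenecyclopent-3-en-1-yl)-3-oxohexanoate, C1 epimers (key-step precursor) | COC(=O)CC(=O)C[C@H](C)C1CC(OCC)=C(C)C1=C | intermediate
16 | cyclised oxocarbenium ion | CC[O+]=C1CC2C(=C1C)CC(C(=O)OC)C(=O)C[C@@H]2C | intermediate
17 | ethyl hemiketal at C3 | CCOC1(O)CC2C(=C1C)CC(C(=O)OC)C(=O)C[C@@H]2C | intermediate
18 | methyl (8S)-3,8-dimethyl-2,6-dioxo-1,2,4,5,6,7,8,8a-octahydroazulene-5-carboxylate, C1 and C7 epimers (key-step product) | O=C1C[C@H](C)C2CC(=O)C(C)=C2CC1C(=O)OC | intermediate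
19 | methyl (8S,8aR)-3,8-dimethyl-2,6-dioxo-1,2,4,5,6,7,8,8a-octahydroazulene-5-carboxylate, C7 labile | O=C1C[C@H](C)[C@H]2CC(=O)C(C)=C2CC1C(=O)OC | intermediate
20 | methyl (5S,6R,8S,8aR)-2,6-dihydroxy-3,8-dimethyl-1,2,4,5,6,7,8,8a-octahydroazulene-5-carboxylate | O[C@@H]1C[C@H](C)[C@H]2CC(O)C(C)=C2C[C@@H]1C(=O)OC | intermediate
21 | (5S,6R,8S,8aR)-5-(2-hydroxypropan-2-yl)-3,8-dimethyl-1,2,4,5,6,7,8,8a-octahydroazulene-2,6-diol | O[C@@H]1C[C@H](C)[C@H]2CC(O)C(C)=C2C[C@@H]1C(C)(C)O | intermediate
22 | (5S,6R,8S,8aR)-6-hydroxy-5-(2-hydroxypropan-2-yl)-3,8-dimethyl-4,5,6,7,8,8a-hexahydroazulen-2(1H)-one | O[C@@H]1C[C@H](C)[C@H]2CC(=O)C(C)=C2C[C@@H]1C(C)(C)O | intermediate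
23 | angelic acid, (2Z)-2-methylbut-2-enoic acid | C/C=C(/C)C(=O)O | starting material
24 | angelic 2,4,6-trichlorobenzoic mixed anhydride | C/C=C(/C)C(=O)OC(=O)c1c(Cl)cc(Cl)cc1Cl | intermediate
25 | C8 angelate of 22 | C/C=C(/C)C(=O)O[C@@H]1C[C@H](C)[C@H]2CC(=O)C(C)=C2C[C@@H]1C(C)(C)O | intermediate
26 | torilin | C/C=C(/C)C(=O)O[C@@H]1C[C@H](C)[C@H]2CC(=O)C(C)=C2C[C@@H]1C(C)(C)OC(C)=O | target

**Step count**

Total steps: 16. Longest linear sequence: 16 steps (1 to 26); 3, 10 and 23 enter as purchased materials.

**Steps most likely to fail**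

Step 10. The ethoxydiene may be lost by protonation or by uncontrolled oxidation (oligomerisation of its radical cation) before the C7 radical closes the ring, and the product β-keto ester may be oxidised further. The fallback makes the same C6–C7 bond by two-electron chemistry. It sets out from 15: N-bromosuccinimide with NaHCO3 in aqueous THF at −78 °C should brominate the dienol ether at its terminal carbon C6 and release the enone, giving methyl (5S)-5-[2-(bromomethyl)-3-methyl-4-oxocyclopent-2-en-1-yl]-3-oxohexanoate F1. Cs2CO3 in MeCN at high dilution should then close the seven-membered ring by intramolecular C-alkylation of the β-keto ester at C7 with the allylic bromide. The fallback comes back to the route at 18.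

Step 11. The equilibrium at C1 may be slow or not sufficiently one-sided, because the acidic β-keto ester consumes base and the γ-deprotonation of the enone competes with aldol side reactions. The fallback fixes C1 before the ring is closed, by separation and recycling instead of a late thermodynamic funnel. It sets out from 7: chromatography should separate the C1 epimers into (5R)-3-ethoxy-2-methyl-5-[(2S)-4-(tert-butyldimethylsilyloxy)butan-2-yl]cyclopent-2-en-1-one F2 and its (5S) epimer F3. F3 is re-equilibrated with DBU (C1 is the α-carbon of the C5 ketone at this stage) and separated again. F2 is taken on with Bu4NF buffered by AcOH, and it comes back to the route at 8 as the single 1R epimer; from the methylenation onward no base strong enough to touch C1 is met, so step 10 would give 19 directly and step 11 is omitted.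

Step 12. Hydride delivery to C8 may show poor facial selectivity relative to the C10 methyl and C1, or reduction may proceed through the wrong C7 epimer, giving the trans hydroxy ester or the cis pair on the opposite face. The fallback replaces substrate control by enzyme control. It sets out from 19: a ketoreductase chosen from a screening panel (NADP+, glucose, glucose dehydrogenase, pH 7 buffer, DMSO co-solvent, 30 °C) should reduce only the C8 ketone, with dynamic kinetic resolution of C7 through the enol, to methyl (5S,6R,8S,8aR)-6-hydroxy-3,8-dimethyl-2-oxo-1,2,4,5,6,7,8,8a-octahydroazulene-5-carboxylate F4. Luche reduction (NaBH4, CeCl3·7H2O, MeOH, −40 °C) of the C3 enone then comes back to the route at 20.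

**Further compounds**

F1 | step 10 | methyl (5S)-5-[2-(bromomethyl)-3-methyl-4-oxocyclopent-2-en-1-yl]-3-oxohexanoate, C1 epimers | COC(=O)CC(=O)C[C@H](C)C1CC(=O)C(C)=C1CBr
F2 | step 11 | (5R)-3-ethoxy-2-methyl-5-[(2S)-4-(tert-butyldimethylsilyloxy)butan-2-yl]cyclopent-2-en-1-one | C[C@@H](CCO[Si](C)(C)C(C)(C)C)[C@H]1CC(OCC)=C(C)C1=O
F3 | step 11 | (5S)-3-ethoxy-2-methyl-5-[(2S)-4-(tert-butyldimethylsilyloxy)butan-2-yl]cyclopent-2-en-1-one | C[C@@H](CCO[Si](C)(C)C(C)(C)C)[C@@H]1CC(OCC)=C(C)C1=O
F4 | step 12 | methyl (5S,6R,8S,8aR)-6-hydroxy-3,8-dimethyl-2-oxo-1,2,4,5,6,7,8,8a-octahydroazulene-5-carboxylate | O[C@@H]1C[C@H](C)[C@H]2CC(=O)C(C)=C2C[C@@H]1C(=O)OC
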